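## Retrosynthetic overview

1. The last operation opens and decarboxylates a temporary six-membered enol lactone. One carbonyl carbon ties the tetronic acid oxygen to the carbon alpha to the sorbyl ketone. It serves as tether and second activator, and it leaves as CO2.
2. Key disconnection: a retro-[4+2] cuts both bonds from the bridgeheads C(CH3) and CH to the CH(CO-sorbyl)–CH(butenolide) bridge. This removes two bridges of the bicyclo[2.2.2]octene at once and gives an (S)-o-quinol diene, made in the flask by dearomatisation of flat 2',3'-dihydrosorbicillin, and a bicyclic dienophile.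
3. Enabling features: the enol double bond C(acyl)=C(OH) between the two bridgeheads is a cyclohexene retron, and the C(=O)–C(CH3)(OH) bridge is a dearomatised resorcinol carbon pair. The tetronic acid O and the acidic CH next to the sorbyl C=O are joined by the path O–C=, C(CH3), CH, CH, so one extra C=O closes a planar six-membered ring that locks and doubly activates the alkene.
4. Dienophile: the butenolide quaternary carbon comes from (R)-lactic acid by self-regeneration of the stereocentre. Claisen acylation and lactonisation then build the tetronic acid, followed by the aldehyde, Knoevenagel condensation with a sorbylacetate, and enol lactonisation.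
5. Ring order: arene carbocycle (bought), butenolide, temporary pyranone, then both new carbocycles of the bicyclooctene in the key step. The temporary ring is removed afterwards.

Key step: step 12

Assumption: the FAD-dependent monooxygenase of step 12 is taken as an accessible recombinant biocatalyst and counts as a catalyst, not as a starting material. Tricarbonyl and tetronic acid units are drawn in the tautomer of the target SMILES.

## Route

Step 1
Reactants: 1 2,4-dimethylresorcinol (2,4-dimethylbenzene-1,3-diol); 2 acetic acid
Product: 3 1-(2,4-dihydroxy-3,5-dimethylphenyl)ethan-1-one (clavatol)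
Conditions: BF3·OEt2 (solvent), 90 °C; aq. NaOAc
Reagents that add atoms: none
Why: Friedel–Crafts C-acylation of the electron-rich resorcinol can only occur at its single free position ortho/para to the two hydroxyl groups, and chelation of the product to boron should prevent over-reaction.

Step 2
Reactants: 3 clavatol; 4 (E)-crotyl bromide ((2E)-1-bromobut-2-ene)
Product: 5 (4E)-1-(2,4-dihydroxy-3,5-dimethylphenyl)hex-4-en-1-one (2',3'-dihydrosorbicillin)
Conditions: LDA (3.3 equiv), THF, −78 to 0 °C; 4 (1.0 equiv), −78 to 0 °C; 1 M HCl; recrystallisation
Reagents that add atoms: none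
Why: Polyanion alkylation, in which the ketone enolate carbon of the trilithiated species is the last-formed and most nucleophilic site, so SN2 attack on the primary allylic bromide should extend the methyl ketone to the (E)-hex-4-enoyl chain with the alkene geometry retained.

Step 3
Reactants: 6 (R)-lactic acid; 7 pivalaldehyde
Product: 8 (2R,5R)-2-tert-butyl-5-methyl-1,3-dioxolan-4-one (cis)
Conditions: p-TsOH·H2O (cat.), pentane, reflux, Dean–Stark; crystallisation from pentane at −78 °C
Reagents that add atoms: none
Why: Acid-catalysed acetalisation (first stage of self-regeneration of stereocentres) should favour the cis-dioxolanone, the new acetal centre being controlled by the lactate stereocentre and upgraded by low-temperature crystallisation.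

Step 4
Reactants: 8 cis-dioxolanone; 9 benzyl chloromethyl ether (BOMCl)
Product: 10 (2R,5S)-5-[(benzyloxy)methyl]-2-tert-butyl-5-methyl-1,3-dioxolan-4-one
Conditions: LDA, THF, −78 °C; then 9, −78 to −30 °C
Reagents that add atoms: none
Why: Diastereoselective enolate alkylation, in which the planar lithium enolate is attacked on the face anti to the tert-butyl group, so that CH2OBn takes the place of the former hydrogen and sets the quaternary (S) centre that becomes the butenolide carbon.

Step 5
Reactants: 10 alkylated dioxolanone; 11 tert-butyl propionate
Product: 13 (5S)-5-[(benzyloxy)methyl]-4-hydroxy-3,5-dimethylfuran-2(5H)-one, via hydroxy keto ester 12 (not isolated)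
Conditions: 11, LDA (excess), THF, −78 °C; then 10, −78 to 0 °C; AcOH quench; then TFA, CH2Cl2, rt
Reagents that add atoms: none
Why: Crossed Claisen acylation of the ester enolate by the dioxolanone carbonyl releases pivalaldehyde and the tertiary alcohol, and acid then cleaves the tert-butyl ester with 5-exo-trig lactonisation to the tetronic acid without touching the quaternary centre.

Step 6
Reactants: 13 tetronic acid
Product: 14 (5S)-5-[(benzyloxy)methyl]-4-(methoxymethoxy)-3,5-dimethylfuran-2(5H)-one
Conditions: MOMCl, iPr2NEt, CH2Cl2, 0 °C
Reagents that add atoms: chloromethyl methyl ether (MOMCl), COCCl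
Why: O-alkylation of the tetronate anion by a hard electrophile masks the acidic, oxidisable enol for the next three steps.

Step 7
Reactants: 14 MOM tetronate
Product: 15 (5S)-5-(hydroxymethyl)-4-(methoxymethoxy)-3,5-dimethylfuran-2(5H)-one
Conditions: H2 (1 atm), Pd/C, EtOAc, rt
Reagents that add atoms: none
Why: Hydrogenolysis of the benzyl ether, to which the tetrasubstituted push–pull double bond of the tetronate should be inert.

Step 8
Reactants: 15 primary alcohol
Product: 16 (2R)-3-(methoxymethoxy)-2,4-dimethyl-5-oxo-2,5-dihydrofuran-2-carbaldehyde
Conditions: Dess–Martin periodinane, CH2Cl2, 0 °C to rt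
Reagents that add atoms: none
Why: Dess–Martin oxidation of a neopentyl-type alcohol gives an aldehyde that has no alpha hydrogen, so it cannot epimerise (the descriptor changes only through the priority rules).

Step 9
Reactants: 17 sorbic acid ((2E,4E)-hexa-2,4-dienoic acid); 18 mono-tert-butyl malonate
Product: 20 tert-butyl (4E,6E)-3-oxoocta-4,6-dienoate, via sorbyl imidazolide 19 (not isolated)
Conditions: 17, CDI, THF, rt; then 18, MgCl2, Et3N, MeCN, rt; 1 M HCl
Reagents that add atoms: none
Why: Decarboxylative Claisen condensation of a magnesium malonate half-ester with an acyl imidazolide acylates at the carbonyl only, so conjugate addition to the dienoyl unit is avoided and both E alkenes are kept.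

Step 10
Reactants: 16 aldehyde; 20 beta-keto ester
Product: 21 tert-butyl (2Z,4E,6E)-2-{[(2S)-3-(methoxymethoxy)-2,4-dimethyl-5-oxo-2,5-dihydrofuran-2-yl]methylidene}-3-oxoocta-4,6-dienoate
Conditions: ethylenediammonium diacetate (cat.), 4 Å MS, CH2Cl2, rt
Reagents that add atoms: none
Why: Knoevenagel condensation of an electron-poor, non-enolisable aldehyde, expected to place the bulky butenolide cis to the ester (Z), the geometry needed next and one that can also be reached by equilibration of the other isomer.

Step 11
Reactants: 21 alkylidene keto ester
Product: 23 (7aS)-6-[(2E,4E)-hexa-2,4-dienoyl]-3,7a-dimethyl-2H-furo[3,2-b]pyran-2,5(7aH)-dione, via seco acid 22 (not isolated)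
Conditions: TFA, wet CH2Cl2, 0 °C to rt; evaporation with toluene; then DCC, CH2Cl2, 0 °C; filtration under argon, used directly
Reagents that add atoms: none
Why: Acidolysis removes the tert-butyl and MOM groups together, and carbodiimide-mediated O-acylation of the tetronic acid (its C-acylation site is blocked by methyl) closes the six-membered enol lactone on the cis-disposed carboxyl group.

Step 12
Reactants: 5 2',3'-dihydrosorbicillin; 23 bicyclic dienophile
Product: 25 endo [4+2] adduct (bicyclo[2.2.2]octenone cis-fused through its new two-carbon bridge to the enol lactone/butenolide bicycle; lactone ring syn to the enol bridge, sorbyl ketone syn to the ketol bridge, tertiary OH syn to the new bridge), via (S)-dihydrosorbicillinol 24 (not isolated)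
Conditions: FAD-dependent monooxygenase (cat., picked from a panel to give (S)-24), NAD+ (cat.), formate dehydrogenase, HCO2Na, air, phosphate buffer pH 8/acetone, 25 °C; extraction into CH2Cl2, Na2SO4; slow addition to 23 (2 equiv), 4 Å MS, CH2Cl2, 0 °C to rt
Reagents that add atoms: dioxygen, O=O
Why: The monooxygenase transfers one oxygen atom of O2 to the methyl-bearing aryl carbon C5 of 5 and dearomatises it to the o-quinol 24, whose ring atoms C2=C3–C4=C5 form a locked s-cis diene that adds suprafacially across the doubly activated C6=C7 bond of 23 in a concerted, asynchronous [4+2] cycloaddition. The closest known reaction type is the Diels–Alder trapping of sorbicillinol-type o-quinols (6-hydroxycyclohexa-2,4-dienones), generated by enzymatic or chemical dearomatisation, by added acceptor alkenes or by the ring enone of a second quinol molecule. Two sigma bonds, C2 of 24 to C6 of 23 and C5 of 24 to C7 of 23, close both new six-membered carbocycles at once by intermolecular two-bond cycloaddition rather than by chain cyclisation: one ring holds the two bridgeheads, the C(=O)–C(CH3)(OH) bridge and the new two-carbon bridge, and its twin holds the enol bridge instead. The carbinol centre (S) is set by the enzyme, the two bridgeheads by attack on the diene face that bears OH rather than CH3, and the two carbons of the new bridge by three elements: cis addition to the ring-locked alkene, endo placement of the lactone ring (exo placement would press the quaternary C7a against the tertiary OH), and approach to the face of 23 opposite its angular 7a-methyl group, so that the two stereochemical sources are matched. The step needs C7, the beta carbon, to bond to the unsubstituted diene terminus, which is the orientation cyclohexa-2,4-dienones show toward acceptor alkenes, and it needs reaction at C6=C7 rather than at the sorbyl alkenes, which the second carbonyl group and the planar ring secure. Self-dimerisation of 24 should be held back by adding its dilute extract slowly to an excess of the more electron-poor 23.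

Step 13
Reactants: 25 adduct
Product: 27 target, (1R,3S,4S,7R,8S)-5-[(4E)-hex-4-enoyl]-7-[(2E,4E)-hexa-2,4-dienoyl]-3,6-dihydroxy-8-[(2S)-3-hydroxy-2,4-dimethyl-5-oxo-2,5-dihydrofuran-2-yl]-1,3-dimethylbicyclo[2.2.2]oct-5-en-2-one, via beta-keto acid 26 (not isolated)
Conditions: LiOH, THF/H2O, 0 °C; then 1 M HCl to pH 2–3, EtOAc, 35 °C
Reagents that add atoms: water, O
Why: Saponification of an activated enol ester followed by beta-keto acid decarboxylation, in which hydroxide attacks the lactone carbonyl because tetronate is by far the best leaving group in 25, acidification lets 26 lose CO2 (which carries off the oxygen brought in by water), and the resulting enol is protonated at C7 on the endo face next to the acidic tetronic OH, placing the sorbyl ketone exo and trans to the butenolide, the thermodynamically preferred arrangement that stays correctable through enolisation.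

## Compound list

1 | 2,4-dimethylresorcinol | Cc1ccc(O)c(C)c1O | starting material
2 | acetic acid | CC(=O)O | starting material
3 | 1-(2,4-dihydroxy-3,5-dimethylphenyl)ethan-1-one (clavatol) | CC(=O)c1cc(C)c(O)c(C)c1O | intermediate
4 | (E)-crotyl bromide | C/C=C/CBr | starting material
5 | 2',3'-dihydrosorbicillin | C/C=C/CCC(=O)c1cc(C)c(O)c(C)c1O | intermediate
6 | (R)-lactic acid | C[C@@H](O)C(=O)O | starting material
7 | pivalaldehyde | CC(C)(C)C=O | starting material
8 | (2R,5R)-2-tert-butyl-5-methyl-1,3-dioxolan-4-one | C[C@H]1O[C@@H](C(C)(C)C)OC1=O | intermediate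
9 | benzyl chloromethyl ether | ClCOCc1ccccc1 | starting material
10 | (2R,5S)-5-[(benzyloxy)methyl]-2-tert-butyl-5-methyl-1,3-dioxolan-4-one | C[C@@]1(COCc2ccccc2)O[C@@H](C(C)(C)C)OC1=O | intermediate
11 | tert-butyl propionate | CCC(=O)OC(C)(C)C | starting material
12 | tert-butyl (4S)-5-(benzyloxy)-4-hydroxy-2,4-dimethyl-3-oxopentanoate (C2 epimers) | CC(C(=O)OC(C)(C)C)C(=O)[C@@](C)(O)COCc1ccccc1 | intermediate
13 | (5S)-5-[(benzyloxy)methyl]-4-hydroxy-3,5-dimethylfuran-2(5H)-one | CC1=C(O)[C@](C)(COCc2ccccc2)OC1=O | intermediate
14 | (5S)-5-[(benzyloxy)methyl]-4-(methoxymethoxy)-3,5-dimethylfuran-2(5H)-one | CC1=C(OCOC)[C@](C)(COCc2ccccc2)OC1=O | intermediate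
15 | (5S)-5-(hydroxymethyl)-4-(methoxymethoxy)-3,5-dimethylfuran-2(5H)-one | CC1=C(OCOC)[C@](C)(CO)OC1=O | intermediate
16 | (2R)-3-(methoxymethoxy)-2,4-dimethyl-5-oxo-2,5-dihydrofuran-2-carbaldehyde | CC1=C(OCOC)[C@](C)(C=O)OC1=O | intermediate
17 | sorbic acid | C/C=C/C=C/C(=O)O | starting material
18 | mono-tert-butyl malonate | CC(C)(C)OC(=O)CC(=O)O | starting material
19 | (2E,4E)-1-(imidazol-1-yl)hexa-2,4-dien-1-one | C/C=C/C=C/C(=O)n1ccnc1 | intermediate
20 | tert-butyl (4E,6E)-3-oxoocta-4,6-dienoate | C/C=C/C=C/C(=O)CC(=O)OC(C)(C)C | intermediate
21 | tert-butyl (2Z,4E,6E)-2-{[(2S)-3-(methoxymethoxy)-2,4-dimethyl-5-oxo-2,5-dihydrofuran-2-yl]methylidene}-3-oxoocta-4,6-dienoate | C/C=C/C=C/C(=O)/C(C(=O)OC(C)(C)C)=C/[C@]1(C)OC(=O)C(C)=C1OCOC | intermediate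
22 | (2Z,4E,6E)-2-{[(2S)-3-hydroxy-2,4-dimethyl-5-oxo-2,5-dihydrofuran-2-yl]methylidene}-3-oxoocta-4,6-dienoic acid | C/C=C/C=C/C(=O)/C(C(=O)O)=C/[C@]1(C)OC(=O)C(C)=C1O | intermediate
23 | (7aS)-6-[(2E,4E)-hexa-2,4-dienoyl]-3,7a-dimethyl-2H-furo[3,2-b]pyran-2,5(7aH)-dione | C/C=C/C=C/C(=O)C1=C[C@]2(C)OC(=O)C(C)=C2OC1=O | intermediate
24 | (6S)-4-[(4E)-hex-4-enoyl]-3,6-dihydroxy-2,6-dimethylcyclohexa-2,4-dien-1-one ((S)-dihydrosorbicillinol) | C/C=C/CCC(=O)C1=C[C@](C)(O)C(=O)C(C)=C1O | intermediate
25 | endo adduct; C(CH3) bridgehead R, CH bridgehead S, carbinol S, quaternary acyl carbon S, adjacent CH S, butenolide carbon S | C/C=C/C=C/C(=O)[C@]12C(=O)OC3=C(C)C(=O)O[C@@]3(C)[C@H]1[C@H]4C(C(=O)CC/C=C/C)=C(O)[C@]2(C)C(=O)[C@@]4(C)O | intermediate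
26 | ring-opened beta-keto acid (carboxyl endo on the quaternary carbon, free tetronic acid) | C/C=C/C=C/C(=O)[C@]1(C(=O)O)[C@@H]([C@]2(C)OC(=O)C(C)=C2O)[C@H]2C(C(=O)CC/C=C/C)=C(O)[C@]1(C)C(=O)[C@@]2(C)O | intermediate
27 | target CNP0539719.2 | C/C=C/C=C/C(=O)[C@@H]1[C@@H]([C@]2(C)OC(=O)C(C)=C2O)[C@H]2C(C(=O)CC/C=C/C)=C(O)[C@]1(C)C(=O)[C@@]2(C)O | target

## Step count and risks

Total step count: 13. Longest linear sequence: 10 steps (3, 4, 5, 6, 7, 8, 10, 11, 12, 13).

Steps most likely to fail:

**Step 12.**
- Risk: the free quinol may be consumed by self-dimerisation, or acylated at its hydroxyl groups by the enol lactone, faster than it cycloadds. The dilute enzymatic stage also limits throughput.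
- Fallback: it sets out from 5 (with 23) and comes back to the route at 27. Wessely oxidation of 5 with Pb(OAc)4 in AcOH/CH2Cl2 should give the racemic acetoxy dienone F1, a storable diene without a free tertiary hydroxyl group. Heated or pressurised with enantiopure 23, it should react in the same endo, oxygen-syn [4+2] mode of 6-acetoxycyclohexa-2,4-dienones and give two diastereomeric adducts. The adduct acetate F2, which derives from the S enantiomer of the diene, is separated from them by chromatography. LiOH as in step 13 then removes the acetate and opens the lactone, and acidification with decarboxylation gives 27.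

**Step 11.**
- Risk: the acid stage may trigger Nazarov-type cyclisation of the cross-conjugated dienone. In addition, the alkene isomer with the ketone cis to the butenolide cannot lactonise.
- Fallback: it sets out from 16 and 17 and comes back at 23. The ring is built in the opposite order. Dilute HCl in THF should free the formyl tetronic acid F3 from 16. Coupling of 17 with Meldrum's acid (DCC, DMAP) should give the sorbyl Meldrum's acid F4. Heating F3 and F4 in toluene over molecular sieves generates the acylketene, which O-acylates the enol. An intramolecular Knoevenagel condensation of the 3-acylcoumarin type then closes the pyranone ring of 23.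

**Step 13.**
- Risk: hydroxide may attack the sorbyl ketone (retro-Claisen loss of the side chain) or induce an alpha-ketol shift before the hindered lactone carbonyl reacts.
- Fallback: it sets out from 25 and comes back at 27, and it avoids hydroxide altogether. DMAP-catalysed alcoholysis with allyl alcohol should open the enol lactone to the allyl beta-keto ester F5. Decarboxylative deallylation with Pd(PPh3)4 (zerovalent palladium), HCO2H and Et3N in THF then gives the enol and, after protonation, 27 under nearly neutral conditions.

## Further compounds

F1 | step 12 | rac-6-acetoxy-4-[(4E)-hex-4-enoyl]-3-hydroxy-2,6-dimethylcyclohexa-2,4-dien-1-one | C/C=C/CCC(=O)C1=CC(C)(OC(C)=O)C(=O)C(C)=C1O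
F2 | step 12 | O-acetate of adduct 25 | C/C=C/C=C/C(=O)[C@]12C(=O)OC3=C(C)C(=O)O[C@@]3(C)[C@H]1[C@H]4C(C(=O)CC/C=C/C)=C(O)[C@]2(C)C(=O)[C@@]4(C)OC(C)=O
F3 | step 11 | (2R)-3-hydroxy-2,4-dimethyl-5-oxo-2,5-dihydrofuran-2-carbaldehyde | CC1=C(O)[C@](C)(C=O)OC1=O
F4 | step 11 | 5-[(2E,4E)-1-hydroxyhexa-2,4-dienylidene]-2,2-dimethyl-1,3-dioxane-4,6-dione | C/C=C/C=C/C(O)=C1C(=O)OC(C)(C)OC1=O
F5 | step 13 | allyl ester of beta-keto acid 26 | C/C=C/C=C/C(=O)[C@]1(C(=O)OCC=C)[C@@H]([C@]2(C)OC(=O)C(C)=C2O)[C@H]2C(C(=O)CC/C=C/C)=C(O)[C@]1(C)C(=O)[C@@]2(C)O
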